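**Plan**

- Enabling feature: the carbinol carbon C1 (bearing the 4-methoxyphenyl ring), the methine C2 and the ester-bearing CH2 form an O–C1–C2–CH2–O array that maps onto a six-membered 1,3-dioxan-2-ylium built from the ester's own carbonyl. C1 is a cation-stabilising 4-methoxybenzylic position, and C2 carries the allylic CH2 (C3) of the 3,4-dimethoxycinnamyl unit, the terminus of an aryl-stabilised allyl cation.
- Cuts, in retrosynthetic order: the O–Si bond; then C2–C3 and C1–O together, back to a 4-methoxycinnamyl ester and an aryl vinyl carbinol; then the ester C–O bond (acid plus cinnamyl alcohol); then the C–CO2H bond of the acid (alkenyl bromide from crotonaldehyde).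
- Forward order: acid and 4-methoxycinnamyl alcohol are joined to the ester, then ester and carbinol give the whole skeleton in one step. The only ring, the dioxanylium, forms and opens within that step, so nothing cyclic persists.
- Stereochemistry: the Z enoate comes from (Z)-2-bromobut-2-enal and is carried through bromine–lithium exchange with retention. The E styrenes come from the cinnamate and from terminal attack on the allyl cation. C2 is set by the chiral counter-anion choosing the alkene face, and C1 is relayed from C2 by anti addition across the E alkene (trans-diequatorial ring closure).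

Key step: step 8

The N-triflylphosphoramide is used as the antipode that delivers the (1S,2S) series (C1 = carbinol carbon, C2 = methine; locants 3 and 2 in the ester names). The sense of induction of this ion-pair reaction cannot be predicted, and that antipode is chosen by trial.

**Route**

Step 1
Reactants: 1 ethyl (E)-3-(4-methoxyphenyl)prop-2-enoate
Product: 2 (E)-3-(4-methoxyphenyl)prop-2-en-1-ol
Conditions: i-Bu2AlH (2.2 equiv), CH2Cl2, −78 to 0 °C; Rochelle salt work-up
Reagents that add atoms: none
Why: Hydride reduction of a conjugated ester with i-Bu2AlH proceeds by 1,2-delivery to the allylic alcohol and leaves the E styrene untouched.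

Step 2
Reactants: 3 (E)-but-2-enal
Product: 5 (Z)-2-bromobut-2-enal, via 2,3-dibromobutanal 4 (not isolated)
Conditions: Br2, CH2Cl2, −20 to 0 °C; then Et3N, 0 °C to rt
Reagents that add atoms: bromine, BrBr
Why: Anti bromination of the alkene followed by amine-induced dehydrobromination (loss of the acidic α-hydrogen and the β-bromide, E1cB) should give the more stable α-bromoenal with methyl trans to formyl, which is the Z isomer.

Step 3
Reactants: 5 (Z)-2-bromobut-2-enal
Product: 6 (Z)-2-bromobut-2-en-1-ol
Conditions: NaBH4, CeCl3·7H2O, MeOH, 0 °C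
Reagents that add atoms: none
Why: Luche reduction delivers hydride to the carbonyl only, so the bromoalkene and its geometry are kept.

Step 4
Reactants: 6 (Z)-2-bromobut-2-en-1-ol
Product: 7 tert-butyl{[(Z)-2-bromobut-2-en-1-yl]oxy}diphenylsilane
Conditions: t-BuPh2SiCl, imidazole, CH2Cl2, rt
Reagents that add atoms: tert-butyl(chloro)diphenylsilane, CC(C)(C)[Si](Cl)(c1ccccc1)c1ccccc1
Why: Imidazole-promoted silylation of a primary alcohol installs an ether that tolerates organolithium reagents and strong Brønsted acid.

Step 5
Reactants: 7 tert-butyl{[(Z)-2-bromobut-2-en-1-yl]oxy}diphenylsilane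
Product: 9 (Z)-2-[(tert-butyldiphenylsilyloxy)methyl]but-2-enoic acid, via alkenyllithium 8 (not isolated)
Conditions: t-BuLi (2.1 equiv), Et2O, −78 °C; CO2 (dry gas), −78 to 0 °C; 1 M HCl
Reagents that add atoms: carbon dioxide, O=C=O
Why: Bromine–lithium exchange on an alkenyl bromide retains the double-bond geometry, and carboxylation of 8 at −78 °C should outrun silyl migration or elimination, so the methyl group ends cis to the carboxyl group.

Step 6
Reactants: 9 (Z)-2-[(tert-butyldiphenylsilyloxy)methyl]but-2-enoic acid and 2 (E)-3-(4-methoxyphenyl)prop-2-en-1-ol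
Product: 11 (E)-3-(4-methoxyphenyl)prop-2-enyl (Z)-2-[(tert-butyldiphenylsilyloxy)methyl]but-2-enoate, via mixed anhydride 10 (not isolated)
Conditions: 2,4,6-trichlorobenzoyl chloride, Et3N, toluene, rt; then 2, DMAP, rt
Reagents that add atoms: none
Why: Yamaguchi esterification acylates the primary allylic alcohol through mixed anhydride 10 at room temperature, conditions under which angelate-type Z acids are known to keep their geometry.

Step 7
Reactants: 12 3,4-dimethoxybenzaldehyde
Product: 13 rac-1-(3,4-dimethoxyphenyl)prop-2-en-1-ol
Conditions: CH2=CHMgBr, THF, 0 °C; aqueous work-up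
Reagents that add atoms: vinylmagnesium bromide, C=C[Mg]Br
Why: Grignard addition to the aldehyde gives the branched allylic alcohol, and the racemate suffices because this stereocentre is erased on ionization.

Step 8
Reactants: 11 (E)-3-(4-methoxyphenyl)prop-2-enyl (Z)-2-[(tert-butyldiphenylsilyloxy)methyl]but-2-enoate and 13 rac-1-(3,4-dimethoxyphenyl)prop-2-en-1-ol
Product: 17 (2S,3S)-2-[(E)-3-(3,4-dimethoxyphenyl)prop-2-enyl]-3-hydroxy-3-(4-methoxyphenyl)propyl (Z)-2-[(tert-butyldiphenylsilyloxy)methyl]but-2-enoate, via allyl cation 14 (not isolated), via water 15 (not isolated), via dioxanylium cation 16 (not isolated)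
Conditions: 3,3'-bis(2,4,6-triisopropylphenyl)-1,1'-binaphthyl-2,2'-diyl N-triflylphosphoramide (10 mol%, antipode that gives (2S,3S)-17), 11 (3 equiv), slow addition of 13, toluene, −40 °C, no drying agent; Et3N quench
Reagents that add atoms: none
Why: Proposed new method: the acid ionizes the hydroxyl of 13 to the aryl-stabilised allyl cation 14, held as a contact ion pair with the chiral phosphoramidate; the anisyl-conjugated alkene of 11 attacks the unsubstituted terminus of 14 through its ester-side carbon (C2–C3 bond), the charge developing at C1 is captured by the ester carbonyl oxygen (C1–O bond) to give the 2-alkenyl-1,3-dioxan-2-ylium 16, and the water 15 released in the ionization adds at the acyl carbon, opens the ring and returns the proton to the catalyst. The closest known reaction types are chiral-Brønsted-acid-catalysed dehydrative allylic substitutions through ion pairs, asymmetric intermolecular Prins reactions of styrenes, and cation–olefin additions terminated by a neighbouring acyloxy group. The one ring, the transient dioxanylium, closes in the 6-endo mode (both alkene carbons in the ring) onto the benzylic cation through a chair-like array with the aryl group on C1 and the new side chain on C2 both equatorial. C2 is set by the chiral counter-anion, which selects the alkene face that bonds to the cation it escorts; C1 is relayed from C2 because anti addition across the E alkene with trans-diequatorial closure is the low-energy path, and any later ionization at C1 re-closes to the same trans ring. The step needs ionization of 13 in preference to 11 (secondary, doubly activated alcohol against a primary ester), terminal attack on the cation (conjugation is kept and the E styrene results), and reaction at the cinnamyl alkene of 11 in preference to its electron-poor enoate, the arene rings and the product styrene; capture by the carbonyl makes only the addition to 11 irreversible, and the excess of 11 with slow addition of 13 supports this. The primary ester is expected as the thermodynamic outcome, since the secondary 4-methoxybenzylic ester isomer returns to 16 under the acid.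

Step 9
Reactants: 17 (2S,3S)-2-[(E)-3-(3,4-dimethoxyphenyl)prop-2-enyl]-3-hydroxy-3-(4-methoxyphenyl)propyl (Z)-2-[(tert-butyldiphenylsilyloxy)methyl]but-2-enoate
Product: 18 (2S,3S)-2-[(E)-3-(3,4-dimethoxyphenyl)prop-2-enyl]-3-hydroxy-3-(4-methoxyphenyl)propyl (Z)-2-(hydroxymethyl)but-2-enoate
Conditions: HF·pyridine, pyridine, THF, 0 °C to rt
Reagents that add atoms: none
Why: Buffered fluoride cleaves the Si–O bond of the primary silyl ether, and the primary ester, the Z enoate, both E styrenes and the two stereocentres should be untouched under these near-neutral conditions.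

**Compound list**

1 | ethyl (E)-3-(4-methoxyphenyl)prop-2-enoate | CCOC(=O)/C=C/c1ccc(OC)cc1 | starting material
2 | (E)-3-(4-methoxyphenyl)prop-2-en-1-ol | OC/C=C/c1ccc(OC)cc1 | intermediate
3 | (E)-but-2-enal (crotonaldehyde) | C/C=C/C=O | starting material
4 | rac-(2R,3S)-2,3-dibromobutanal | C[C@H](Br)[C@H](Br)C=O | intermediate (not isolated)
5 | (Z)-2-bromobut-2-enal | C/C=C(/C=O)Br | intermediate
6 | (Z)-2-bromobut-2-en-1-ol | C/C=C(/CO)Br | intermediate
7 | tert-butyl{[(Z)-2-bromobut-2-en-1-yl]oxy}diphenylsilane | C/C=C(/CO[Si](c1ccccc1)(c1ccccc1)C(C)(C)C)Br | intermediate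
8 | [(E)-1-(tert-butyldiphenylsilyloxy)but-2-en-2-yl]lithium | C/C=C(/CO[Si](c1ccccc1)(c1ccccc1)C(C)(C)C)[Li] | intermediate (not isolated)
9 | (Z)-2-[(tert-butyldiphenylsilyloxy)methyl]but-2-enoic acid | C/C=C(/CO[Si](c1ccccc1)(c1ccccc1)C(C)(C)C)C(=O)O | intermediate
10 | (Z)-2-[(tert-butyldiphenylsilyloxy)methyl]but-2-enoic 2,4,6-trichlorobenzoic anhydride | C/C=C(/CO[Si](c1ccccc1)(c1ccccc1)C(C)(C)C)C(=O)OC(=O)c1c(Cl)cc(Cl)cc1Cl | intermediate (not isolated)
11 | (E)-3-(4-methoxyphenyl)prop-2-enyl (Z)-2-[(tert-butyldiphenylsilyloxy)methyl]but-2-enoate | C/C=C(/CO[Si](c1ccccc1)(c1ccccc1)C(C)(C)C)C(=O)OC/C=C/c1ccc(OC)cc1 | intermediate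
12 | 3,4-dimethoxybenzaldehyde | COc1ccc(C=O)cc1OC | starting material
13 | rac-1-(3,4-dimethoxyphenyl)prop-2-en-1-ol | C=CC(O)c1ccc(OC)c(OC)c1 | intermediate
14 | 1-(3,4-dimethoxyphenyl)allyl cation (3,4-dimethoxycinnamyl cation), paired with the chiral phosphoramidate | C=C[CH+]c1ccc(OC)c(OC)c1 | intermediate (not isolated)
15 | water, released on ionization of 13 and consumed in opening 16 | O | intermediate (not isolated)
16 | (4S,5S)-2-[(Z)-1-(tert-butyldiphenylsilyloxy)but-2-en-2-yl]-5-[(E)-3-(3,4-dimethoxyphenyl)prop-2-enyl]-4-(4-methoxyphenyl)-1,3-dioxan-2-ylium | C/C=C(/CO[Si](c1ccccc1)(c1ccccc1)C(C)(C)C)C2=[O+][C@H](c3ccc(OC)cc3)[C@@H](C/C=C/c3ccc(OC)c(OC)c3)CO2 | intermediate (not isolated)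
17 | (2S,3S)-2-[(E)-3-(3,4-dimethoxyphenyl)prop-2-enyl]-3-hydroxy-3-(4-methoxyphenyl)propyl (Z)-2-[(tert-butyldiphenylsilyloxy)methyl]but-2-enoate | C/C=C(/CO[Si](c1ccccc1)(c1ccccc1)C(C)(C)C)C(=O)OC[C@H](C/C=C/c1ccc(OC)c(OC)c1)[C@H](O)c1ccc(OC)cc1 | intermediate
18 | (2S,3S)-2-[(E)-3-(3,4-dimethoxyphenyl)prop-2-enyl]-3-hydroxy-3-(4-methoxyphenyl)propyl (Z)-2-(hydroxymethyl)but-2-enoate | C/C=C(/CO)C(=O)OC[C@H](C/C=C/c1ccc(OC)c(OC)c1)[C@H](O)c1ccc(OC)cc1 | target

**Count**

Total steps: 9. Longest linear sequence: 7 steps (3 to 18 through steps 2, 3, 4, 5, 6, 8 and 9).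

**Steps most likely to fail**

Step 8. Several processes may go wrong:
- poor facial selection by the counter-anion in an intermolecular addition with no hydrogen-bond handle on the alkene;
- further cation–olefin addition to the product styrene (oligomerization);
- scrambling through ionization of the cinnamyl ester;
- erosion of the Z enoate geometry while the acyl group is held as the alkenyl-dioxanylium.

The fallback uses known chemistry, sets out from 13 and returns at 17. Alcohol 13 is treated with PBr3 (Et2O, −10 °C, allylic transposition) to give (E)-4-(3-bromoprop-1-enyl)-1,2-dimethoxybenzene F1. Commercial ethyl 3-(4-methoxyphenyl)-3-oxopropanoate is hydrogenated over RuCl2[(R)-BINAP] (Noyori) to ethyl (S)-3-hydroxy-3-(4-methoxyphenyl)propanoate F2. Its dianion, formed with lithium diisopropylamide (2.2 equiv, THF, −78 to −20 °C), is alkylated with F1 (Fráter–Seebach alkylation, anti to the carbinol substituent in the lithium chelate). This should give ethyl (2R,3S)-2-[(E)-3-(3,4-dimethoxyphenyl)prop-2-enyl]-3-hydroxy-3-(4-methoxyphenyl)propanoate F3. Reduction with LiAlH4 (THF, 0 °C) gives (1S,2S)-2-[(E)-3-(3,4-dimethoxyphenyl)prop-2-enyl]-1-(4-methoxyphenyl)propane-1,3-diol F4. Its primary hydroxyl is acylated selectively with acid 9 under the Yamaguchi conditions of step 6 to give 17.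

Step 5. The alkenyllithium may undergo silyl shift from oxygen to carbon, lose silanolate by β-elimination, or lose its geometry before it is carboxylated. The fallback replaces the organolithium by a palladium-catalysed carbonylation, sets out from 7 and returns at 9. Bromide 7 is methoxycarbonylated with retention of geometry (PdCl2(PPh3)2, CO at 1 atm, MeOH, Et3N, DMF, 70 °C) to methyl (Z)-2-[(tert-butyldiphenylsilyloxy)methyl]but-2-enoate F5. The ester is cleaved with Me3SnOH (1,2-dichloroethane, 70 °C) to acid 9.

Step 6. The activated acyl group may isomerize from Z to E through reversible conjugate addition of the nucleophilic catalyst to the mixed anhydride or acylpyridinium. The fallback activates the alcohol and not the acid, sets out from 9 and 2, and returns at 11. A Mitsunobu esterification (PPh3, diisopropyl azodicarboxylate, THF, 0 °C) joins 9 and 2 directly to 11 without any new intermediate.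

**Further compounds**

F1 | step 8 | (E)-4-(3-bromoprop-1-enyl)-1,2-dimethoxybenzene | COc1ccc(/C=C/CBr)cc1OC
F2 | step 8 | ethyl (S)-3-hydroxy-3-(4-methoxyphenyl)propanoate | CCOC(=O)C[C@H](O)c1ccc(OC)cc1
F3 | step 8 | ethyl (2R,3S)-2-[(E)-3-(3,4-dimethoxyphenyl)prop-2-enyl]-3-hydroxy-3-(4-methoxyphenyl)propanoate | CCOC(=O)[C@H](C/C=C/c1ccc(OC)c(OC)c1)[C@H](O)c1ccc(OC)cc1
F4 | step 8 | (1S,2S)-2-[(E)-3-(3,4-dimethoxyphenyl)prop-2-enyl]-1-(4-methoxyphenyl)propane-1,3-diol | OC[C@H](C/C=C/c1ccc(OC)c(OC)c1)[C@H](O)c1ccc(OC)cc1
F5 | step 5 | methyl (Z)-2-[(tert-butyldiphenylsilyloxy)methyl]but-2-enoate | C/C=C(/CO[Si](c1ccccc1)(c1ccccc1)C(C)(C)C)C(=O)OC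
F0 | step 6 | none | none
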